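**Plan**

- Retrosynthesis: after removing the three late O-methyl groups, the 7-O-tert-butyl and the 4'-O-benzyl group, ring A is cut at C8–C8a, which unfolds it to a 4-hydroxy-4-(pyranonyl)cyclobutenone.
- The cyclobutenone is cut at C5–C4a into a 5-magnesiated 2-aryl-3-methoxy-4-pyranone and tert-butyl methyl squarate; the C2–C1' bond is cut back to a 2-bromo-3-methoxy-4-pyranone and an arylboronic acid.
- Enabling feature: C5, C6, C7 and C8 are four contiguous oxygen-bearing carbons, i.e. a squarate four-carbon unit fused onto the C4a=C8a double bond of a 2-aryl-3-methoxy-4-pyranone.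
- Forward order: ring C is bought as pyromeconic acid, ring B is attached by cross-coupling, the four-membered ring is attached at pyranone C5, and ring A is closed last by thermal ring opening and six-electron electrocyclization.
- Stereochemistry: the target is achiral; the only stereocentre made on the way (the carbinol carbon of the cyclobutenone, racemic) becomes sp2 carbon C5 in the ring-forming step.

Key step: step 7

Assumption: the pyranonylmagnesium reagent is taken to attack the mixed squarate at the carbonyl flanked by the methoxy-bearing carbon, away from the tert-butoxy group. This is argued from sterics and conjugation, not from a direct precedent on this mixed squarate.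

**Step 1**
Reactants: 1 3-hydroxy-4H-pyran-4-one (pyromeconic acid)
Product: 2 2-bromo-3-hydroxy-4H-pyran-4-one
Conditions: NBS (1.0 equiv), MeCN, 0 °C to rt
Reagents that add atoms: N-bromosuccinimide, O=C1CCC(=O)N1Br
Why: Electrophilic bromination of an enol: the 3-hydroxyl makes C2 the most nucleophilic ring carbon, the same ortho position at which kojic acid and allomaltol are halogenated, so the 2-bromide should form selectively.

**Step 2**
Reactants: 2 2-bromo-3-hydroxy-4H-pyran-4-one
Product: 3 2-bromo-3-methoxy-4H-pyran-4-one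
Conditions: MeI, K2CO3, acetone, reflux
Reagents that add atoms: iodomethane, CI
Why: Williamson O-methylation of the acidic enolic hydroxyl, as in the preparation of maltol methyl ether, fixes the 3-methoxy group before any organometallic step.

**Step 3**
Reactants: 3 2-bromo-3-methoxy-4H-pyran-4-one; 4 4-(benzyloxy)phenylboronic acid
Product: 5 2-[4-(benzyloxy)phenyl]-3-methoxy-4H-pyran-4-one
Conditions: Pd(PPh3)4 (5 mol %), K2CO3, dioxane–H2O, 80 °C
Reagents that add atoms: none
Why: Suzuki–Miyaura coupling; the C2–Br bond is that of a vinylogous acyl bromide and adds readily to zerovalent palladium, so the aryl group should be transferred under mild carbonate conditions without opening the pyranone.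

**Step 4**
Reactants: 5 2-[4-(benzyloxy)phenyl]-3-methoxy-4H-pyran-4-one
Product: 6 2-[4-(benzyloxy)phenyl]-5-iodo-3-methoxy-4H-pyran-4-one
Conditions: I2 (0.6 equiv), (NH4)2Ce(NO3)6 (1.1 equiv), MeCN, rt to 50 °C
Reagents that add atoms: iodine, II
Why: Electrophilic iodination at the carbon alpha to the carbonyl (the beta-carbon of the ring enol ether), the reaction that converts flavones into 3-iodoflavones; C5 is the only such position free, and the benzyloxyphenyl ring is deactivated by conjugation with the pyranone.

**Step 5**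
Reactants: 7 3,4-dichlorocyclobut-3-ene-1,2-dione (squaric acid dichloride)
Product: 9 3-tert-butoxy-4-methoxycyclobut-3-ene-1,2-dione, via 3-chloro-4-methoxycyclobut-3-ene-1,2-dione 8 (not isolated)
Conditions: MeOH (1.0 equiv), CH2Cl2, 0 °C to rt, N2 sweep, evaporate; then KOtBu (1.0 equiv), THF, −78 °C
Reagents that add atoms: methanol, CO; potassium tert-butoxide, CC(C)(C)[O-].[K+]
Why: Two successive addition–elimination reactions at the vinylogous acid chloride carbons; the first methoxy group deactivates the remaining C–Cl so that one equivalent of methanol should stop at the ester chloride, and tert-butoxide then displaces chloride, a far better leaving group than methoxide.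

**Step 6**
Reactants: 6 2-[4-(benzyloxy)phenyl]-5-iodo-3-methoxy-4H-pyran-4-one; 9 3-tert-butoxy-4-methoxycyclobut-3-ene-1,2-dione
Product: 11 racemic 2-tert-butoxy-4-hydroxy-3-methoxy-4-[2-(4-benzyloxyphenyl)-3-methoxy-4-oxo-4H-pyran-5-yl]cyclobut-2-en-1-one, via pyranon-5-ylmagnesium chloride 10 (not isolated)
Conditions: i-PrMgCl·LiCl (1.05 equiv), THF, −60 °C; then cannulate into 9 (1.2 equiv), THF, −78 °C; aq. NH4Cl
Reagents that add atoms: none
Why: Iodine–magnesium exchange on the alpha-iodoenone is fast at low temperature, and the vinylmagnesium reagent adds 1,2 to a squarate carbonyl (the standard entry to 4-hydroxycyclobutenones); attack is expected at the carbonyl next to the methoxy-bearing carbon because the tert-butyl group shields the other carbonyl and, twisted out of conjugation, donates less into the one attacked; the new carbinol stereocentre forms as a racemate, which does not matter because it is lost in step 7.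

**Step 7**
Reactants: 11 racemic 2-tert-butoxy-4-hydroxy-3-methoxy-4-[2-(4-benzyloxyphenyl)-3-methoxy-4-oxo-4H-pyran-5-yl]cyclobut-2-en-1-one
Product: 14 4'-benzyloxy-7-tert-butoxy-5,8-dihydroxy-3,6-dimethoxyflavone, via (Z)-dienylketene 12 (not isolated), via cyclohexa-2,4-dienone tautomer 13 (not isolated)
Conditions: degassed toluene (0.02 M), 110 °C, Ar
Reagents that add atoms: none
Why: Heating should trigger the thermally allowed conrotatory four-electron opening of the bond between the ketone carbon and the carbinol carbon of the cyclobutenone, with the hydroxyl rotating outward so that the pyranonyl group turns inward and the ketene carbon of (Z)-dienylketene 12 lies next to pyranone C6. A disrotatory six-electron electrocyclization of the ketene C=C, the enol C=C and the pyranone C5=C6 bond then forms the C8–C8a bond and closes ring A as cyclohexa-2,4-dienone 13, and a proton shift from C8a to the C8 oxygen aromatizes ring A and restores the 4-pyranone. The closest known reaction type is the Moore rearrangement of 4-alkenyl- and 4-heteroaryl-4-hydroxycyclobutenones to hydroquinones, in which alkoxy groups on the cyclobutenone lower the ring-opening temperature. No stereocentre remains, since the racemic carbinol centre becomes sp2 carbon C5 and the transient sp3 centre at C8a is erased by enolization. The step needs outward torquoselectivity of the hydroxyl, which the donor oxygen on the carbinol carbon provides, and closure at a single carbon, which is assured because pyranone C4 is the carbonyl carbon and only C6 can end the triene.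

**Step 8**
Reactants: 14 4'-benzyloxy-7-tert-butoxy-5,8-dihydroxy-3,6-dimethoxyflavone
Product: 15 4'-benzyloxy-7-tert-butoxy-3,5,6,8-tetramethoxyflavone
Conditions: MeI (excess), K2CO3, degassed DMF, 40 °C, Ar
Reagents that add atoms: iodomethane, CI
Why: Double Williamson O-methylation of the hydroquinone; the hydrogen-bonded 5-hydroxyl needs mild warming and excess reagent, exclusion of oxygen keeps the dianion from oxidizing to the 5,8-quinone, and the tert-butyl and benzyl ethers are inert to base.

**Step 9**
Reactants: 15 4'-benzyloxy-7-tert-butoxy-3,5,6,8-tetramethoxyflavone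
Product: 16 4'-benzyloxy-7-hydroxy-3,5,6,8-tetramethoxyflavone
Conditions: CF3CO2H–CH2Cl2 (1:4), 0 °C to rt
Reagents that add atoms: none
Why: Acidolysis of an aryl tert-butyl ether through the tert-butyl cation, lost as 2-methylpropene, is fast in trifluoroacetic acid at room temperature, where aryl methyl ethers, the benzyl ether and the flavone core should persist.

**Step 10**
Reactants: 16 4'-benzyloxy-7-hydroxy-3,5,6,8-tetramethoxyflavone
Product: 17 7,4'-dihydroxy-3,5,6,8-tetramethoxyflavone (target)
Conditions: H2 (1 atm), 10% Pd/C, EtOAc–MeOH, rt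
Reagents that add atoms: none
Why: Catalytic hydrogenolysis of a benzyl aryl ether is selective here, since the tetrasubstituted C2=C3 bond of a 3-methoxyflavone and the aryl methyl ethers are not reduced under one atmosphere of hydrogen at room temperature.

**Compound list**

1 | 3-hydroxy-4H-pyran-4-one (pyromeconic acid) | O=c1ccocc1O | starting material
2 | 2-bromo-3-hydroxy-4H-pyran-4-one | O=c1ccoc(Br)c1O | intermediate
3 | 2-bromo-3-methoxy-4H-pyran-4-one | COc1c(Br)occc1=O | intermediate
4 | 4-(benzyloxy)phenylboronic acid | OB(O)c1ccc(OCc2ccccc2)cc1 | starting material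
5 | 2-[4-(benzyloxy)phenyl]-3-methoxy-4H-pyran-4-one | COc1c(-c2ccc(OCc3ccccc3)cc2)occc1=O | intermediate
6 | 2-[4-(benzyloxy)phenyl]-5-iodo-3-methoxy-4H-pyran-4-one | COc1c(-c2ccc(OCc3ccccc3)cc2)occ(I)c1=O | intermediate
7 | 3,4-dichlorocyclobut-3-ene-1,2-dione (squaric acid dichloride) | O=C1C(=O)C(Cl)=C1Cl | starting material
8 | 3-chloro-4-methoxycyclobut-3-ene-1,2-dione | COC1=C(Cl)C(=O)C1=O | intermediate
9 | 3-tert-butoxy-4-methoxycyclobut-3-ene-1,2-dione | COC1=C(OC(C)(C)C)C(=O)C1=O | intermediate
10 | [2-(4-benzyloxyphenyl)-3-methoxy-4-oxo-4H-pyran-5-yl]magnesium chloride | COc1c(-c2ccc(OCc3ccccc3)cc2)occ([Mg]Cl)c1=O | intermediate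
11 | racemic 2-tert-butoxy-4-hydroxy-3-methoxy-4-[2-(4-benzyloxyphenyl)-3-methoxy-4-oxo-4H-pyran-5-yl]cyclobut-2-en-1-one | O=C1C(OC(C)(C)C)=C(OC)C1(O)c1coc(-c2ccc(OCc3ccccc3)cc2)c(OC)c1=O | intermediate
12 | (Z)-dienylketene: (Z)-2-tert-butoxy-4-hydroxy-3-methoxy-4-[2-(4-benzyloxyphenyl)-3-methoxy-4-oxo-4H-pyran-5-yl]buta-1,3-dien-1-one | O=C=C(OC(C)(C)C)/C(OC)=C(O)\c1coc(-c2ccc(OCc3ccccc3)cc2)c(OC)c1=O | intermediate
13 | racemic 2-(4-benzyloxyphenyl)-7-tert-butoxy-5-hydroxy-3,6-dimethoxy-8aH-chromene-4,8-dione (cyclohexa-2,4-dienone tautomer, sp3 carbon at C8a) | O=C1C(OC(C)(C)C)=C(OC)C(O)=C2C(=O)C(OC)=C(c3ccc(OCc4ccccc4)cc3)OC12 | intermediate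
14 | 4'-benzyloxy-7-tert-butoxy-5,8-dihydroxy-3,6-dimethoxyflavone | COc1c(OC(C)(C)C)c(O)c2oc(-c3ccc(OCc4ccccc4)cc3)c(OC)c(=O)c2c1O | intermediate
15 | 4'-benzyloxy-7-tert-butoxy-3,5,6,8-tetramethoxyflavone | COc1c(OC(C)(C)C)c(OC)c2oc(-c3ccc(OCc4ccccc4)cc3)c(OC)c(=O)c2c1OC | intermediate
16 | 4'-benzyloxy-7-hydroxy-3,5,6,8-tetramethoxyflavone | COc1c(O)c(OC)c2oc(-c3ccc(OCc4ccccc4)cc3)c(OC)c(=O)c2c1OC | intermediate
17 | 7,4'-dihydroxy-3,5,6,8-tetramethoxyflavone | COc1c(O)c(OC)c2oc(-c3ccc(O)cc3)c(OC)c(=O)c2c1OC | target

**Step count**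

Total: 10 steps. Longest linear sequence: 9 steps (steps 1–4 and 6–10, from 1 to 17); step 5 is a one-step side branch.

**Steps most likely to fail**

Step 7. The ketene may be captured by the free tertiary hydroxyl (lactonization after partial inward rotation), the squarate adduct may revert by retro-addition, or 2-methylpropene may be lost thermally from the tert-butoxy group before ring closure. The fallback sets out from 11 and masks the hydroxyl, so that a siloxy donor drives the ring opening and no free hydroxyl is left to trap the ketene. Silylation with Et3SiOTf and 2,6-lutidine in CH2Cl2 at −78 °C should give racemic 2-tert-butoxy-3-methoxy-4-(triethylsilyloxy)-4-[2-(4-benzyloxyphenyl)-3-methoxy-4-oxo-4H-pyran-5-yl]cyclobut-2-en-1-one F1. Thermolysis in toluene should then give 4'-benzyloxy-7-tert-butoxy-8-hydroxy-3,6-dimethoxy-5-(triethylsilyloxy)flavone F2, and desilylation with Bu4NF buffered with acetic acid in THF at 0 °C comes back to the route at 14.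

Step 6. The two squarate carbonyls may be poorly discriminated, giving the regioisomeric carbinol, and the magnesiated pyranone may open by beta-elimination of the ring oxygen if it warms. The fallback sets out from 6 and removes the regiochemical question by using a symmetrical squarate, at the cost of a longer end game.
- Exchange as in step 6 gives 10, which is added to commercial 3,4-di-tert-butoxycyclobut-3-ene-1,2-dione to give racemic 2,3-di-tert-butoxy-4-hydroxy-4-[2-(4-benzyloxyphenyl)-3-methoxy-4-oxo-4H-pyran-5-yl]cyclobut-2-en-1-one F3.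
- Thermolysis in toluene should give 4'-benzyloxy-6,7-di-tert-butoxy-5,8-dihydroxy-3-methoxyflavone F4, and MeI with K2CO3 then gives 4'-benzyloxy-6,7-di-tert-butoxy-3,5,8-trimethoxyflavone F5.
- Trifluoroacetic acid removes both tert-butyl groups to give 4'-benzyloxy-6,7-dihydroxy-3,5,8-trimethoxyflavone F6.
- One equivalent of benzyl bromide with K2CO3 should alkylate the more acidic 7-hydroxyl (para to the carbonyl-bearing C4a) to give 4',7-bis(benzyloxy)-6-hydroxy-3,5,8-trimethoxyflavone F7, and MeI with K2CO3 gives 4',7-bis(benzyloxy)-3,5,6,8-tetramethoxyflavone F8.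
- Hydrogenolysis of both benzyl ethers over Pd/C comes back to the route at 17.

Step 8. The hydroquinone dianion may be oxidized by traces of air to the quinone faster than it is alkylated, and the hydrogen-bonded 5-hydroxyl may alkylate incompletely. The fallback sets out from 14 and goes through the quinone on purpose. Oxidation with Ag2O in CH2Cl2 should give 2-(4-benzyloxyphenyl)-7-tert-butoxy-3,6-dimethoxychromene-4,5,8-trione F9, a stable compound that can be purified. Reductive methylation in one flask (Na2S2O4, Bu4NBr, KOH, Me2SO4, THF–H2O), in which the quinone is reduced and both phenoxides are alkylated under phase transfer, comes back to the route at 15.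

**Further compounds**

F1 | step 7 | racemic 2-tert-butoxy-3-methoxy-4-(triethylsilyloxy)-4-[2-(4-benzyloxyphenyl)-3-methoxy-4-oxo-4H-pyran-5-yl]cyclobut-2-en-1-one | O=C1C(OC(C)(C)C)=C(OC)C1(O[Si](CC)(CC)CC)c1coc(-c2ccc(OCc3ccccc3)cc2)c(OC)c1=O
F2 | step 7 | 4'-benzyloxy-7-tert-butoxy-8-hydroxy-3,6-dimethoxy-5-(triethylsilyloxy)flavone | COc1c(OC(C)(C)C)c(O)c2oc(-c3ccc(OCc4ccccc4)cc3)c(OC)c(=O)c2c1O[Si](CC)(CC)CC
F3 | step 6 | racemic 2,3-di-tert-butoxy-4-hydroxy-4-[2-(4-benzyloxyphenyl)-3-methoxy-4-oxo-4H-pyran-5-yl]cyclobut-2-en-1-one | O=C1C(OC(C)(C)C)=C(OC(C)(C)C)C1(O)c1coc(-c2ccc(OCc3ccccc3)cc2)c(OC)c1=O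
F4 | step 6 | 4'-benzyloxy-6,7-di-tert-butoxy-5,8-dihydroxy-3-methoxyflavone | CC(C)(C)Oc1c(OC(C)(C)C)c(O)c2oc(-c3ccc(OCc4ccccc4)cc3)c(OC)c(=O)c2c1O
F5 | step 6 | 4'-benzyloxy-6,7-di-tert-butoxy-3,5,8-trimethoxyflavone | CC(C)(C)Oc1c(OC(C)(C)C)c(OC)c2oc(-c3ccc(OCc4ccccc4)cc3)c(OC)c(=O)c2c1OC
F6 | step 6 | 4'-benzyloxy-6,7-dihydroxy-3,5,8-trimethoxyflavone | Oc1c(O)c(OC)c2oc(-c3ccc(OCc4ccccc4)cc3)c(OC)c(=O)c2c1OC
F7 | step 6 | 4',7-bis(benzyloxy)-6-hydroxy-3,5,8-trimethoxyflavone | Oc1c(OCc5ccccc5)c(OC)c2oc(-c3ccc(OCc4ccccc4)cc3)c(OC)c(=O)c2c1OC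
F8 | step 6 | 4',7-bis(benzyloxy)-3,5,6,8-tetramethoxyflavone | COc1c(OCc5ccccc5)c(OC)c2oc(-c3ccc(OCc4ccccc4)cc3)c(OC)c(=O)c2c1OC
F9 | step 8 | 2-(4-benzyloxyphenyl)-7-tert-butoxy-3,6-dimethoxychromene-4,5,8-trione | COC1=C(OC(C)(C)C)C(=O)c2oc(-c3ccc(OCc4ccccc4)cc3)c(OC)c(=O)c2C1=O
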